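**Plan**

- Retrosynthesis: the pyrimidine C2–NH2 bond is cut first (ammonia on a 2-chloropyrimidine), then the two benzo-ring bonds C3a–C4 and C7–C7a, then the bond from indole C3 to pyrimidine C4.
- Enabling feature: C4–C5(Br)–C6(Br)–C7 of the indole is a symmetric four-carbon diene unit, the carbon chain of 3,4-dibromothiophene 1,1-dioxide. C3a=C7a is the enamine-type double bond of an N-acyl 2,3-dihydropyrrole that already carries the pyrimidine at C3.
- Forward: a Heck coupling joins the pyrimidine to the five-membered nitrogen ring. The six-membered carbocycle is closed on the enecarbamate bond by (4+2) cycloaddition with loss of SO2. DDQ aromatizes first the carbocycle and then the nitrogen ring, and ammonia removes Boc and installs NH2.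
- Stereochemistry: the target is achiral. The sp3 centres C3, C3a and C7a exist only between steps 2 and 4 (racemic, cis ring fusion) and are all erased on aromatization.

Key step: step 3

Assumption: 2-chloro-4-iodopyrimidine is taken as a catalogue compound; every chiral intermediate is racemic and is drawn as one enantiomer with its relative configuration.

**Route**

Step 1
Reactants: 1 3,4-dibromothiophene
Product: 3 3,4-dibromothiophene 1,1-dioxide, via 3,4-dibromothiophene 1-oxide 2 (not isolated)
Conditions: (CF3CO)2O, H2O2 (50% aq), CH2Cl2, 0 °C → rt; crystallize, store cold, use promptly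
Reagents that add atoms: trifluoroperacetic acid, OOC(=O)C(F)(F)F (oxygen donor, formed in the flask from hydrogen peroxide, OO, and trifluoroacetic anhydride, O=C(OC(=O)C(F)(F)F)C(F)(F)F)
Why: Peracid S-oxidation of a thiophene, in which trifluoroperacetic acid is electrophilic enough for the bromine-deactivated sulfur, the sulfoxide 2 is oxidized faster than 1, and the 3,4-dihalo substitution should make the dioxide persistent enough to isolate.

Step 2
Reactants: 4 tert-butyl 2,5-dihydro-1H-pyrrole-1-carboxylate (3 equiv); 5 2-chloro-4-iodopyrimidine
Product: 6 tert-butyl 3-(2-chloropyrimidin-4-yl)-2,3-dihydro-1H-pyrrole-1-carboxylate (racemic)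
Conditions: Pd(OAc)2 (5 mol %), P(o-tol)3 (10 mol %), Ag2CO3 (1.0 equiv), MeCN, 70 °C; chromatography on Et3N-deactivated silica
Reagents that add atoms: none
Why: Mizoroki–Heck arylation of an N-acyl-3-pyrroline, in which the C–I bond (not C–Cl) adds to zerovalent palladium, syn carbopalladation of the symmetric alkene leaves only a hydrogen of the CH2 next to nitrogen syn to palladium so that β-hydride elimination places the double bond as the enecarbamate, and Ag2CO3 removes iodide so that the palladium hydride does not re-add and move the double bond toward the pyrimidine; C3 forms racemic.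

Step 3
Reactants: 3 3,4-dibromothiophene 1,1-dioxide (1.5 equiv); 6 tert-butyl 3-(2-chloropyrimidin-4-yl)-2,3-dihydro-1H-pyrrole-1-carboxylate
Product: 8 tert-butyl cis-5,6-dibromo-3-(2-chloropyrimidin-4-yl)-2,3,3a,7a-tetrahydro-1H-indole-1-carboxylate, via bridged sulfone adduct 7 (not isolated)
Conditions: 3 added over 4 h to 6, 2,6-di-tert-butylpyridine (10 mol %), PhMe, 80 °C, N2 sweep; product carried on without storage
Reagents that add atoms: none
Why: An inverse-electron-demand Diels–Alder reaction, in which the low-lying LUMO of the cyclic sulfonyl diene 3 meets the HOMO of the enecarbamate 6, should give the 7-thiabicyclo[2.2.1]heptene dioxide 7, which loses SO2 in a thermally allowed cheletropic step below the reaction temperature. The closest known reaction type is the benzannulation of alkenes with 3,4-dihalothiophene 1,1-dioxides, which delivers 2,3-dihalocyclohexa-1,3-dienes by the same cycloaddition and extrusion. The six-membered carbocycle is closed by intermolecular (4+2) annulation onto the five-membered ring, forming C3a–C4 and C7–C7a together. C3a and C7a are set cis by suprafacial addition to the cis ring alkene, and their relation to C3 is set by approach of the diene to the face opposite the pyrimidinyl group (substrate control); as all three centres are removed in step 4, a weaker facial preference would cost nothing. The selectivity that matters is cross-cycloaddition over self-dimerization of 3 and over acid damage to 6, which should be secured by the matched electron demand of the enecarbamate, by a low stationary concentration of 3 and by sweeping out SO2 over a hindered base. Because both termini of the diene are equivalent, only one constitution is possible and the two bromines are delivered to C5 and C6.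

Step 4
Reactants: 8 tert-butyl cis-5,6-dibromo-3-(2-chloropyrimidin-4-yl)-2,3,3a,7a-tetrahydro-1H-indole-1-carboxylate
Product: 10 tert-butyl 5,6-dibromo-3-(2-chloropyrimidin-4-yl)-1H-indole-1-carboxylate, via N-Boc indoline 9 (not isolated)
Conditions: DDQ (2.5 equiv), 1,4-dioxane, rt, then 100 °C
Reagents that add atoms: none
Why: Quinone dehydrogenation, in which hydride loss from the allylic, nitrogen-bearing C7a–H and proton loss from C3a aromatize the carbocycle at room temperature and a second equivalent at 100 °C takes hydride from C2 next to the carbamate nitrogen and the acidic C3 proton, as known for N-acyl indolines; because H2 is removed rather than a leaving group, both bromines and the C7a–N bond are kept and the three stereocentres vanish.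

Step 5
Reactants: 10 tert-butyl 5,6-dibromo-3-(2-chloropyrimidin-4-yl)-1H-indole-1-carboxylate
Product: 12 meridianin F, via N-H chloropyrimidinyl indole 11 (not isolated)
Conditions: NH3 (2 M in i-PrOH, large excess), sealed tube, 110 °C
Reagents that add atoms: ammonia, N
Why: Ammonolysis of the indole N-carbamate (an acyl-azole-type, activated carbamate) followed by SNAr addition–elimination of ammonia at pyrimidine C2, which is flanked by two ring nitrogens, while the aryl bromides are inert without a metal catalyst.

**Compound list**

1 | 3,4-dibromothiophene | Brc1cscc1Br | starting material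
2 | 3,4-dibromothiophene 1-oxide | O=S1C=C(Br)C(Br)=C1 | intermediate (not isolated)
3 | 3,4-dibromothiophene 1,1-dioxide | O=S1(=O)C=C(Br)C(Br)=C1 | intermediate
4 | tert-butyl 2,5-dihydro-1H-pyrrole-1-carboxylate | CC(C)(C)OC(=O)N1CC=CC1 | starting material
5 | 2-chloro-4-iodopyrimidine | Clc1nccc(I)n1 | starting material
6 | tert-butyl 3-(2-chloropyrimidin-4-yl)-2,3-dihydro-1H-pyrrole-1-carboxylate (racemic, one enantiomer drawn) | CC(C)(C)OC(=O)N1C[C@H](c2ccnc(Cl)n2)C=C1 | intermediate
7 | tert-butyl 5,6-dibromo-3-(2-chloropyrimidin-4-yl)-2,3,3a,4,7,7a-hexahydro-1H-4,7-epithioindole-1-carboxylate 8,8-dioxide (racemic; cis ring fusion, pyrimidinyl on the face away from the bicycle, endo adduct drawn with the pyrrolidine ring anti to the SO2 bridge; bridgehead centres are lost on extrusion) | CC(C)(C)OC(=O)N1C[C@H](c2ccnc(Cl)n2)[C@H]2[C@H]3C(Br)=C(Br)[C@@H]([C@@H]12)S3(=O)=O | intermediate (not isolated)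
8 | tert-butyl 5,6-dibromo-3-(2-chloropyrimidin-4-yl)-2,3,3a,7a-tetrahydro-1H-indole-1-carboxylate (racemic; cis-fused, pyrimidinyl cis to H3a and trans to the C3a–C4 bond) | CC(C)(C)OC(=O)N1C[C@H](c2ccnc(Cl)n2)[C@H]2C=C(Br)C(Br)=C[C@@H]12 | intermediate
9 | tert-butyl 5,6-dibromo-3-(2-chloropyrimidin-4-yl)-2,3-dihydro-1H-indole-1-carboxylate (racemic, one enantiomer drawn) | CC(C)(C)OC(=O)N1C[C@H](c2ccnc(Cl)n2)c2cc(Br)c(Br)cc21 | intermediate (not isolated)
10 | tert-butyl 5,6-dibromo-3-(2-chloropyrimidin-4-yl)-1H-indole-1-carboxylate | CC(C)(C)OC(=O)n1cc(-c2ccnc(Cl)n2)c2cc(Br)c(Br)cc21 | intermediate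
11 | 5,6-dibromo-3-(2-chloropyrimidin-4-yl)-1H-indole | Clc1nccc(-c2c[nH]c3cc(Br)c(Br)cc23)n1 | intermediate (not isolated)
12 | meridianin F, 4-(5,6-dibromo-1H-indol-3-yl)pyrimidin-2-amine (achiral) | Nc1nccc(-c2c[nH]c3cc(Br)c(Br)cc23)n1 | target

**Step count**

Total steps: 5. Longest linear sequence: 4 steps (steps 2, 3, 4, 5 from 4 and 5; the branch through step 1 is equally long).

**Steps most likely to fail**

Step 3. Self-dimerization of the dioxide with SO2 loss, or acid-induced breakdown of the C3-substituted enecarbamate, may outpace the cross-cycloaddition. The fallback sets out from 3 and returns at 11; it keeps the ring construction but attaches the pyrimidine afterwards. Compound 3 is heated in toluene at 80 °C with a large excess of commercial tert-butyl 2,3-dihydro-1H-pyrrole-1-carboxylate, an unhindered partner that can be used in quantity. This should give, through the bridged sulfone tert-butyl 5,6-dibromo-2,3,3a,4,7,7a-hexahydro-1H-4,7-epithioindole-1-carboxylate 8,8-dioxide F1 (not isolated), the cis-fused diene tert-butyl 5,6-dibromo-2,3,3a,7a-tetrahydro-1H-indole-1-carboxylate F2. DDQ (1.1 equiv, rt) should aromatize it to tert-butyl 5,6-dibromo-2,3-dihydro-1H-indole-1-carboxylate F3. CF3CO2H in CH2Cl2 should free 5,6-dibromo-2,3-dihydro-1H-indole F4, and MnO2 in CH2Cl2 should dehydrogenate that to 5,6-dibromo-1H-indole F5. Friedel–Crafts-type heteroarylation of F5 at C3 with 2,4-dichloropyrimidine and AlCl3 (1,2-dimethoxyethane, 80 °C) should then give 11, which takes the ammonia treatment of step 5.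

Step 2. The pyrimidine nitrogens may tie up the palladium, and re-addition of palladium hydride may shift the new double bond toward the pyrimidine. The fallback sets out from 5 and returns at 6; it makes the aryl–carbon bond by conjugate addition and the enecarbamate by lactam reduction and dehydration. Iodine–magnesium exchange on 5 (i-PrMgCl·LiCl, THF, −78 °C) should give (2-chloropyrimidin-4-yl)magnesium chloride F6. Its CuBr·SMe2-catalysed 1,4-addition to commercial tert-butyl 2-oxo-2,5-dihydro-1H-pyrrole-1-carboxylate should give, after NH4Cl work-up, tert-butyl 4-(2-chloropyrimidin-4-yl)-2-oxopyrrolidine-1-carboxylate F7. Reduction of the imide-type carbonyl with i-Bu2AlH (THF, −78 °C) should give the lactamol tert-butyl 4-(2-chloropyrimidin-4-yl)-2-hydroxypyrrolidine-1-carboxylate F8. Acid-catalysed dehydration (pyridinium p-toluenesulfonate, toluene, 90 °C, molecular sieves) should then give 6.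

Step 4. The second dehydrogenation may stall at the indoline stage, because the carbamate nitrogen gives little help to hydride loss, while the acidic hydroquinone slowly strips the Boc group. The fallback sets out from 9 and returns at 11. Step 4 is stopped at 9 (DDQ 1.1 equiv, rt). Boc is removed with CF3CO2H in CH2Cl2 to give 5,6-dibromo-3-(2-chloropyrimidin-4-yl)-2,3-dihydro-1H-indole F9. The free indoline is dehydrogenated with MnO2 (CH2Cl2, rt) to 11, which goes into the ammonia step.

**Further compounds**

F1 | step 3 | tert-butyl 5,6-dibromo-2,3,3a,4,7,7a-hexahydro-1H-4,7-epithioindole-1-carboxylate 8,8-dioxide (racemic, cis-fused, endo drawn; not isolated) | CC(C)(C)OC(=O)N1CC[C@H]2[C@H]3C(Br)=C(Br)[C@@H]([C@@H]12)S3(=O)=O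
F2 | step 3 | tert-butyl cis-5,6-dibromo-2,3,3a,7a-tetrahydro-1H-indole-1-carboxylate (racemic) | CC(C)(C)OC(=O)N1CC[C@H]2C=C(Br)C(Br)=C[C@@H]12
F3 | step 3 | tert-butyl 5,6-dibromo-2,3-dihydro-1H-indole-1-carboxylate | CC(C)(C)OC(=O)N1CCc2cc(Br)c(Br)cc21
F4 | step 3 | 5,6-dibromo-2,3-dihydro-1H-indole | Brc1cc2c(cc1Br)NCC2
F5 | step 3 | 5,6-dibromo-1H-indole | Brc1cc2cc[nH]c2cc1Br
F6 | step 2 | (2-chloropyrimidin-4-yl)magnesium chloride (not isolated) | Clc1nccc([Mg]Cl)n1
F7 | step 2 | tert-butyl 4-(2-chloropyrimidin-4-yl)-2-oxopyrrolidine-1-carboxylate (racemic, one enantiomer drawn) | CC(C)(C)OC(=O)N1C[C@H](c2ccnc(Cl)n2)CC1=O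
F8 | step 2 | tert-butyl 4-(2-chloropyrimidin-4-yl)-2-hydroxypyrrolidine-1-carboxylate (racemic, both epimers at the hemiaminal carbon) | CC(C)(C)OC(=O)N1C[C@H](c2ccnc(Cl)n2)CC1O
F9 | step 4 | 5,6-dibromo-3-(2-chloropyrimidin-4-yl)-2,3-dihydro-1H-indole (racemic, one enantiomer drawn) | Clc1nccc([C@H]2CNc3cc(Br)c(Br)cc32)n1
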